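Reciprocal minutes are the unit of the quantity we carry through this flask: follow one partner molecule and ask its chance per minute of ending in product.

| setting | alder | elm | maple | oak | ash |
|---|---|---|---|---|---|
| substrate | 0.0500 M | 0.0200 M | 0.0500 M | 0.0250 M | 0.0500 M |
| partner | 0.0750 M | 0.0450 M | 0.0370 M | 0.0750 M | 0.0120 M |
| free catalyst | 0.00250 M | 0.00250 M | 0.00250 M | 0.00250 M | 0.00250 M |
| time |  |  |  |  | 130 min |

| run | time / min | [product] / M |
|---|---|---|
| alder run | 9.9 | 4 × 10⁻⁴ |
| alder run | 30 | 0.0056 |
| alder run | 57 | 0.0160 |
| alder run | 91 | 0.0265 |
| alder run | 130 | 0.0363 |
| elm run | 9.9 | 9 × 10⁻⁴ |
| elm run | 30 | 0.0022 |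
| elm run | 57 | 0.0073 |
| elm run | 91 | 0.0119 |
| elm run | 130 | 0.0152 |
| maple run | 9.9 | 2 × 10⁻⁴ |
| maple run | 30 | 0.0060 |
| maple run | 57 | 0.0149 |
| maple run | 91 | 0.0247 |
| maple run | 130 | 0.0322 |
| oak run | 9.9 | 9 × 10⁻⁴ |
| oak run | 30 | 0.0034 |
| oak run | 57 | 0.0084 |
| oak run | 91 | 0.0136 |
| oak run | 130 | 0.0181 |

(readings scatter by 3 × 10⁻⁴ M)

- Overall: substrate + partner -> product, with free catalyst as catalyst.
- Constant volume, constant temperature.
- What is held in complexes is read along with the free species.
- An order is taken over about fifteen percent of the charge, up and down.

* how the opening rate goes with [substrate] round the charge of the alder run: the exponent of the rate at two percent of substrate gone to product (one fixed amount of product, the same in the runs compared)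
* how the opening rate goes with [partner] round the charge of the alder run: the exponent of the rate at two percent of substrate gone to product
* the elm run starts with 0.0300 M less of substrate and of partner than the alder run, and with no product. Compared where both hold the same amount of substrate, once fifteen percent of what the elm run was charged with has turned into product, is the elm run faster, slower or alike (within a tenth)?
* product in the ash run at 130 min, as a share of the substrate charged

Each product takes up one partner, so partner left is the charge minus the product read. We reckon the ash share and leave the other questions to the forecast. The bound from above is the charge: in the ash run partner is the limiting reagent, 0.0120 M against 0.0500 M of substrate, so the share cannot pass 24.0%.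

An estimated bound from below comes from the maple run, which at 91 min holds 0.0123 M of partner, close to the ash charge. Between that reading and the one at 130 min, a partner molecule in the maple run has a chance per minute κ, the logarithm of the ratio of partner at the two readings divided by the time between them, of 0.0241 min⁻¹. This is a pseudo-first-order constant, and as a reading it carries the scatter. The window before it gives 0.0172 min⁻¹, less than κ, so in the maple run the chance rises as partner falls, and holding it at κ should understate the ash run. The ash run also keeps at least 0.0380 M of substrate, more than the 0.0253 M of the maple run at that reading. We further count no product in the ash run for the first 30 min, though the maple run had made 0.0060 M by then. Partner left at 130 min is then estimated at 0.00107 M, which puts our estimated floor at 21.9%. We commit to the bracket from that floor to 24.0%.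

The forecast gives orders of 0.9 in substrate and 0.2 in partner, calls the elm run slower, and puts the ash share at 23.5%, inside our bracket, on the ground that “Near-saturation in partner means it is essentially used up”.

The mechanism behind the readings is this.

    active catalyst + substrate → loaded catalyst + by-product (9.840 M⁻¹ min⁻¹)
    loaded catalyst + partner → product + active catalyst (15.30 M⁻¹ min⁻¹)
    free catalyst → active catalyst (0.04404 min⁻¹)
    active catalyst + partner ⇌ idle catalyst-reagent complex, settled at all times (13.80 M⁻¹)

The flask gives orders of 0.49 and −0.13, the elm run slower, and an ash share of 23.3%, inside the bracket. The pairing of active catalyst with partner to the idle catalyst-reagent complex makes no difference to that share. The ash run leaves 3.49 × 10⁻⁴ M of partner unturned, so its mean chance over the 100 min we counted is 0.0354 min⁻¹, more than κ. In the alder run, partner goes from 0.0500 M at 85.8 min, where the product made comes to half of the substrate charged, to 0.0387 M at 130 min, a chance of 0.00579 min⁻¹, a quarter of the maple κ of 0.0241 min⁻¹.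

(The runs are simulated for an exercise; the scatter is artificial.)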